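**Plan**
- Cuts: first the aryl C–C(=O) bond of the ketone (retro-Fries/Friedel–Crafts), giving 2-(4-methylpentyl)resorcinol 5 and 4,5-dichloropyrrole-2-carbonyl chloride 10. Then the aryl C2–CH2 bond of 5 and the two pyrrole C–Cl bonds of 10.
- Enabling feature: the benzene ring is a 2-alkylresorcinol with a mirror plane through C2 (isohexyl) and C5. C4 and C6 are equivalent, each ortho to one OH and para to the other. C2 is blocked and C5 is meta to both oxygens. The ketone of the target sits next to an OH and closes a six-membered O–H···O=C chelate.
- Consequence: an acyl group parked on either oxygen (a temporary ester tether) can move to carbon, by ortho or para shift, only to the position the target needs. No group on the phenols or the pyrrole N–H is needed, and the union gives the target itself.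
- Forward: both rings are bought, none is built. The isohexyl chain goes onto the arene (steps 1–2). The pyrrole is dichlorinated while held as an activated acyl derivative (steps 3–5), as in the presumed biosynthesis, where a carrier-bound pyrrolyl thioester is chlorinated before its acyl group passes to carbon. Step 6 is the union.
- Stereochemistry: the target has no stereocentre and no stereogenic double bond, so nothing has to be set.

Key step: step 6

Assumption: the SMILES holds no stereocentre, so the compound is achiral and the request for a single enantiomer is met by the constitution alone.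

**Step 1**
Reactants: 1 1,3-dimethoxybenzene; 2 1-bromo-4-methylpentane
Product: 4 1,3-dimethoxy-2-(4-methylpentyl)benzene, via (2,6-dimethoxyphenyl)lithium 3 (not isolated)
Conditions: n-BuLi (1.1 equiv), THF, 0 °C → rt, 2 h; then 2 (1.2 equiv), 0 °C → 50 °C
Reagents that add atoms: none
Why: Directed ortho-metalation should remove the C2–H between the two coordinating methoxy groups to give 3, which should then displace bromide from the unhindered primary bromide 2 in an SN2 alkylation, with no stereocentre formed.

**Step 2**
Reactants: 4 1,3-dimethoxy-2-(4-methylpentyl)benzene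
Product: 5 2-(4-methylpentyl)benzene-1,3-diol
Conditions: BBr3 (2.5 equiv), CH2Cl2, −78 °C → rt; then H2O, 0 °C
Reagents that add atoms: none
Why: Standard BBr3 cleavage of aryl methyl ethers (O–B complexation, then SN2 attack of bromide on methyl) should free both phenols, and the saturated side chain is inert to it.

**Step 3**
Reactants: 6 2,2,2-trichloro-1-(1H-pyrrol-2-yl)ethan-1-one
Product: 8 2,2,2-trichloro-1-(4,5-dichloro-1H-pyrrol-2-yl)ethan-1-one, via 4-chloro ketone 7 (not isolated)
Conditions: SO2Cl2 (2.2 equiv), CHCl3, 0 °C → rt, dark
Reagents that add atoms: sulfuryl chloride, O=S(=O)(Cl)Cl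
Why: In this electrophilic aromatic chlorination of a 2-acylpyrrole the trichloroacetyl group tames the ring and sends the first chlorine to C4 (7) and the second to the free α-position C5, while C3 next to the bulky acceptor is the least reactive site, so two equivalents should stop at 8.

**Step 4**
Reactants: 8 2,2,2-trichloro-1-(4,5-dichloro-1H-pyrrol-2-yl)ethan-1-one
Product: 9 4,5-dichloro-1H-pyrrole-2-carboxylic acid
Conditions: 2 M aq NaOH (3 equiv), THF, rt; then 2 M HCl to pH 2
Reagents that add atoms: sodium hydroxide, [Na+].[OH-]
Why: In this haloform-type acyl cleavage hydroxide adds to the very electrophilic ketone and the trichloromethyl anion leaves as chloroform, so the carboxylate should form at room temperature without touching the ring chlorines.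

**Step 5**
Reactants: 9 4,5-dichloro-1H-pyrrole-2-carboxylic acid
Product: 10 4,5-dichloro-1H-pyrrole-2-carbonyl chloride
Conditions: (COCl)2 (1.5 equiv), DMF (cat.), CH2Cl2, 0 °C → rt; evaporate, use crude at once
Reagents that add atoms: oxalyl chloride, O=C(Cl)C(=O)Cl
Why: Acid chloride formation through the catalytic Vilsmeier-type chloroiminium salt runs cold and without base, which the electron-poor N–H pyrrole should tolerate.

**Step 6**
Reactants: 5 2-(4-methylpentyl)benzene-1,3-diol; 10 4,5-dichloro-1H-pyrrole-2-carbonyl chloride
Product: 12 (4,5-dichloro-1H-pyrrol-2-yl)[2,4-dihydroxy-3-(4-methylpentyl)phenyl]methanone, via resorcinol monoester 11 (not isolated)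
Conditions: 5 (1.3 equiv), Et3N (1.05 equiv), CH2Cl2, 0 °C, 1 h; then AlCl3 (5 equiv), 0 °C → reflux; then 1 M HCl, 0 °C
Reagents that add atoms: none
Why: Et3N-mediated O-acylation should first tie the halves together as monoester 11, a temporary C–O tether; AlCl3 then binds the ester carbonyl and the phenol oxygen, the acyl–O bond ionises to an aluminium resorcinolate and the pyrrole-stabilised acylium ion, this ion adds to ring carbon, and loss of H+ gives the ketone, which is locked as a six-membered Al chelate with the neighbouring phenolate, so that the O→C transfer is irreversible. The closest known reaction type is the one-pot esterification/Fries rearrangement of resorcinols with aroyl chlorides, the O-tethered form of the Friedel–Crafts acylation. No ring is closed and no stereocentre is formed. The step needs site selectivity on the benzene ring, and the substrate secures it: C2 carries the isohexyl chain, C5 is meta to both oxygens, and C4 and C6 are exchanged by the mirror plane through C2 and C5, so that ortho shift, para shift and any intermolecular acyl transfer all end in the same ketone. It also needs mono- over bis-acylation and arene over pyrrole attack: the slight excess of 5 and the deactivation of the ring by the chelated first acyl group serve the former, and the two chlorines and the carbonyl group make pyrrole C3 and N–H too poor as nucleophiles for the latter. Acidic work-up should break the chelate and give 12 directly, with no protecting group left to remove.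

**Compound list**
1 | 1,3-dimethoxybenzene | COc1cccc(OC)c1 | starting material
2 | 1-bromo-4-methylpentane | CC(C)CCCBr | starting material
3 | (2,6-dimethoxyphenyl)lithium | [Li]c1c(OC)cccc1OC | intermediate
4 | 1,3-dimethoxy-2-(4-methylpentyl)benzene | COc1cccc(OC)c1CCCC(C)C | intermediate
5 | 2-(4-methylpentyl)benzene-1,3-diol | CC(C)CCCc1c(O)cccc1O | intermediate
6 | 2,2,2-trichloro-1-(1H-pyrrol-2-yl)ethan-1-one | O=C(c1ccc[nH]1)C(Cl)(Cl)Cl | starting material
7 | 2,2,2-trichloro-1-(4-chloro-1H-pyrrol-2-yl)ethan-1-one | O=C(c1cc(Cl)c[nH]1)C(Cl)(Cl)Cl | intermediate
8 | 2,2,2-trichloro-1-(4,5-dichloro-1H-pyrrol-2-yl)ethan-1-one | O=C(c1cc(Cl)c(Cl)[nH]1)C(Cl)(Cl)Cl | intermediate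
9 | 4,5-dichloro-1H-pyrrole-2-carboxylic acid | OC(=O)c1cc(Cl)c(Cl)[nH]1 | intermediate
10 | 4,5-dichloro-1H-pyrrole-2-carbonyl chloride | ClC(=O)c1cc(Cl)c(Cl)[nH]1 | intermediate
11 | 3-hydroxy-2-(4-methylpentyl)phenyl 4,5-dichloro-1H-pyrrole-2-carboxylate | CC(C)CCCc1c(O)cccc1OC(=O)c1cc(Cl)c(Cl)[nH]1 | intermediate
12 | (4,5-dichloro-1H-pyrrol-2-yl)[2,4-dihydroxy-3-(4-methylpentyl)phenyl]methanone | CC(C)CCCc1c(O)ccc(C(=O)c2cc(Cl)c(Cl)[nH]2)c1O | target

Total step count: 6. Longest linear sequence: 4 steps (6 → 8 → 9 → 10 → 12). The arene branch (1 → 4 → 5) joins at step 6.

**Steps most likely to fail**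

1. Step 6.
   - What may go wrong: the sequence may stall at the ester stage, because the pyrrole-stabilised acylium ion is a weak electrophile. Acyl groups may also pile up on one ring (second acylation at C6), or the pyrrole may degrade under prolonged Lewis acid treatment.
   - Fallback: it reverses the polarity demand (aryl nucleophile as an organometal, phenols masked), sets out from 4 and 10, and returns at 12.
   - Aryl partner: bromination of 4 (NBS, MeCN, 0 °C) at the position ortho/para to the two methoxy groups should give 1-bromo-2,4-dimethoxy-3-(4-methylpentyl)benzene F1.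
   - Acyl partner: 10 with MeNH(OMe)·HCl and Et3N in CH2Cl2 should give 4,5-dichloro-N-methoxy-N-methyl-1H-pyrrole-2-carboxamide F2.
   - Coupling: bromine–lithium exchange on F1 (n-BuLi, THF, −78 °C) gives [2,4-dimethoxy-3-(4-methylpentyl)phenyl]lithium F3. About two equivalents are added to F2, the first only removing the N–H proton. The stable chelated adduct should collapse on NH4Cl quench to (4,5-dichloro-1H-pyrrol-2-yl)[2,4-dimethoxy-3-(4-methylpentyl)phenyl]methanone F4.
   - Return: BBr3 (CH2Cl2, −78 °C → rt) then cleaves both methyl ethers to give 12.

2. Step 1.
   - What may go wrong: the hindered aryllithium may alkylate slowly, and bromide 2 may be lost through elimination.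
   - Fallback: the C–C bond is made by carbonyl addition instead, setting out from 1 (through 3) and returning at 4.
   - Sequence: 3 is added to commercial 4-methylpentanal (THF, −78 °C) to give racemic 1-(2,6-dimethoxyphenyl)-4-methylpentan-1-ol F5. Ionic deoxygenation (Et3SiH, TFA, CH2Cl2, 0 °C) through the benzylic cation, stabilised by both ortho-methoxy groups, erases the carbinol centre and gives 4.

3. Step 5.
   - What may go wrong: the N–H acid chloride may condense with itself by N-acylation on concentration, or hydrolyse on handling.
   - Fallback: it avoids the acid chloride altogether, sets out from 9 and returns at 11.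
   - Sequence: a Steglich-type esterification of 9 with excess 5 (EDC·HCl, cat. DMAP, CH2Cl2, rt) should give monoester 11. This is isolated by chromatography with recovery of 5 and then taken into the AlCl3 stage of step 6. The fallback makes no compound outside the list (F0).

**Further compounds**
F1 | step 6 | 1-bromo-2,4-dimethoxy-3-(4-methylpentyl)benzene | COc1ccc(Br)c(OC)c1CCCC(C)C
F2 | step 6 | 4,5-dichloro-N-methoxy-N-methyl-1H-pyrrole-2-carboxamide | CON(C)C(=O)c1cc(Cl)c(Cl)[nH]1
F3 | step 6 | [2,4-dimethoxy-3-(4-methylpentyl)phenyl]lithium | [Li]c1ccc(OC)c(CCCC(C)C)c1OC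
F4 | step 6 | (4,5-dichloro-1H-pyrrol-2-yl)[2,4-dimethoxy-3-(4-methylpentyl)phenyl]methanone | COc1ccc(C(=O)c2cc(Cl)c(Cl)[nH]2)c(OC)c1CCCC(C)C
F5 | step 1 | 1-(2,6-dimethoxyphenyl)-4-methylpentan-1-ol (racemic) | COc1cccc(OC)c1C(O)CCC(C)C
F0 | step 5 | none | none
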